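**Strategy.** The benzoquinone ring is cut into a squaric-acid-derived four-carbon unit (ring carbons C1–C4, side chain on C3) and the two carbons of methoxyacetylene (C5 with its methoxyl, C6 with its hydrogen). This exploits the fact that four ring carbons (C1, C2, C4, C5) carry oxygen and C6 carries the only ring hydrogen. Heating a 4-hydroxy-4-(methoxyethynyl)cyclobutenone should forge the C4–C5 bond, close the six-membered ring and reach the quinone oxidation level without an oxidant. The precursor bears tert-butoxy at the future C2 and the finished (R)-2-acetoxypentadecyl chain at the future C3, whose stereocentre comes from (R)-epichlorohydrin, so that only tert-butyl cleavage follows.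

Key step: step 6

**Remarks on the chemistry (assumptions)**
- Numbering: quinone C1 (C=O), C2 (OH), C3 (side chain), C4 (C=O), C5 (OMe), C6 (H); side chain C1' (ring CH2), C2' (carbinol carbon).
- The side-chain oxygen is carried as the acetate of the target from step 3 onward, not as a silyl ether. A free C2' hydroxyl on the quinone could close onto C2 with loss of tert-butanol, and a protecting-group exchange after the key step is avoided.
- The stereochemistry was checked: (R)-epichlorohydrin maps onto the (R)-carbinol of the target. No bond to C2' is made or broken; only dianion 6 formally becomes S, because CH2Li ranks below the alkyl chain.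
- Transient O-metal salts of numbered alcohols are not numbered separately, except 7, which is never protonated.
- The ring carbinol carbon of 16 forms as both epimers. This is immaterial because it becomes the C1 carbonyl.

**Route**

Step 1
Reactants: 1 1-bromododecane; 2 (R)-epichlorohydrin
Product: 4 (R)-1-chloropentadecan-2-ol, via dodecylmagnesium bromide 3 (not isolated)
Conditions: Mg, THF, 40 °C; then CuI (10 mol %), 2, THF, −40 → 0 °C; sat. aq. NH4Cl
Reagents that add atoms: none
Why: Copper-catalysed Grignard opening of the terminal epoxide (SN2 at the unsubstituted oxirane carbon, faster than displacement of the primary chloride) should give the chlorohydrin, and since no bond to the stereocentre is made or broken the (R) configuration of 2 is carried over.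

Step 2
Reactants: 4 (R)-1-chloropentadecan-2-ol; 5 di-tert-butyl squarate
Product: 10 3-tert-butoxy-4-[(R)-2-hydroxypentadecyl]cyclobut-3-ene-1,2-dione, via dilithio alkoxide 6 (not isolated), via dilithium squarate adduct 7 (not isolated), via bis(trifluoroacetate) 8 (not isolated), via dione trifluoroacetate 9 (not isolated)
Conditions: n-BuLi (1.0 equiv), THF, −78 °C; LiC10H8 (lithium naphthalenide, 2.0 equiv), −78 °C; cannulate into 5 (1.2 equiv), THF, −78 °C; TFAA (2.5 equiv), −78 → −40 °C; sat. aq. NaHCO3, 0 °C → rt
Reagents that add atoms: none
Why: O-Deprotonation followed by reductive lithiation of the C–Cl bond (arene-radical-anion lithiation of a chlorohydrin) should give the β-oxido alkyllithium 6, which does not β-eliminate at −78 °C because lithium oxide is a very poor leaving group; its 1,2-addition to one squarate carbonyl and in situ trifluoroacetylation should then trigger the usual ionisation and loss of the tert-butyl group from the oxygen next to the former carbonyl (squarate addition/rearrangement to a 3-alkoxy-4-alkylcyclobutenedione), the bicarbonate work-up hydrolysing the labile side-chain trifluoroacetate and the stereocentre staying untouched.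

Step 3
Reactants: 10 3-tert-butoxy-4-[(R)-2-hydroxypentadecyl]cyclobut-3-ene-1,2-dione
Product: 11 (R)-1-(2-tert-butoxy-3,4-dioxocyclobut-1-en-1-yl)pentadecan-2-yl acetate
Conditions: Ac2O (1.5 equiv), pyridine, DMAP (5 mol %), CH2Cl2, 0 °C
Reagents that add atoms: acetic anhydride, CC(=O)OC(C)=O
Why: DMAP-catalysed O-acetylation of the only hydroxyl should install the ester of the target with a weak amine base that cannot deprotonate C1' of the dione, with retention at C2' because its C–O bond is not touched.

Step 4
Reactants: 12 chloroacetaldehyde dimethyl acetal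
Product: 14 methoxyacetylene, via sodium methoxyacetylide 13 (not isolated)
Conditions: NaNH2 (3.1 equiv), liq. NH3, −33 °C; evaporate NH3; cold sat. aq. NaCl, −70 °C; distil into THF at −78 °C, titrate
Reagents that add atoms: none
Why: Twofold amide-induced β-elimination (methanol, then hydrogen chloride) from the α-chloro acetal and deprotonation of the resulting alkyne is the classical alkoxyacetylene synthesis, and protonation with distillation should give an amine-free and alkoxide-free ynol ether for the next step.

Step 5
Reactants: 14 methoxyacetylene; 11 (R)-1-(2-tert-butoxy-3,4-dioxocyclobut-1-en-1-yl)pentadecan-2-yl acetate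
Product: 16 (R)-1-[2-tert-butoxy-3-hydroxy-3-(methoxyethynyl)-4-oxocyclobut-1-en-1-yl]pentadecan-2-yl acetate (both ring-carbinol epimers), via lithium methoxyacetylide 15 (not isolated)
Conditions: 14 (1.2 equiv), n-BuLi (1.1 equiv), THF, −78 °C; then 11, −78 °C; pH 7 phosphate buffer; crude used directly
Reagents that add atoms: none
Why: The lithium acetylide should add 1,2 (acetylide addition to a cyclobutenedione) to the ketone-like carbonyl flanking the tert-butoxy carbon, because the other carbonyl is deactivated as a vinylogous ester, and at −78 °C this very electrophilic carbonyl should outcompete the acetate; the new carbinol centre forms without control and is destroyed in step 6.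

Step 6
Reactants: 16 (R)-1-[2-tert-butoxy-3-hydroxy-3-(methoxyethynyl)-4-oxocyclobut-1-en-1-yl]pentadecan-2-yl acetate
Product: 19 3-[(R)-2-acetoxypentadecyl]-2-tert-butoxy-5-methoxy-1,4-benzoquinone, via alkynyl vinylketene 17 (not isolated), via ring diradical 18 (not isolated)
Conditions: PhMe (0.01 M, degassed), 110 °C
Reagents that add atoms: none
Why: Heat should open the cyclobutenone by conrotatory four-electron electrocyclic cleavage of the bond between the carbonyl and carbinol carbons, the donor hydroxyl rotating outward so that the alkynyl group turns inward, cis to the ketene in 17; this holds for both carbinol epimers. The ketene carbon should then bond to the methoxy-bearing alkyne carbon in a 6-endo-dig closure (the carbocyclic quinone ring, new C4–C5 bond) to give the aryl/phenoxyl diradical 18, which collapses by shift of the hydroxyl hydrogen to C6, so the quinone forms without an oxidant. The closest known reaction type is the Moore rearrangement of 4-alkynyl-4-hydroxycyclobutenones to 1,4-benzoquinones, here with an ynol-ether terminus. No stereocentre is created: the carbinol carbon becomes the C1 carbonyl and C2' is a spectator. The step needs six-membered rather than five-membered closure (to an alkylidenecyclopentenedione); a methoxy terminus gives the exocyclic vinyl radical of the five-membered path no conjugative stabilisation, a methyl ynol ether cannot lose an alkene by retro-ene cleavage as an ethyl one can, and the placement of OMe at C5 and tert-butoxy at C2 is already fixed by the connectivity of 16. Premature thermal loss of 2-methylpropene from the tert-butyl ether would only give target 20 directly.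

Step 7
Reactants: 19 3-[(R)-2-acetoxypentadecyl]-2-tert-butoxy-5-methoxy-1,4-benzoquinone
Product: 20 3-[(R)-2-acetoxypentadecyl]-2-hydroxy-5-methoxy-1,4-benzoquinone (CNP0332196.1)
Conditions: TFA/CH2Cl2 (1:4), 0 °C → rt
Reagents that add atoms: none
Why: Acid-mediated cleavage of the tert-butyl vinylogous ester (E1 loss of the tert-butyl cation as 2-methylpropene) should free the C2 hydroxyl, while the secondary acetate, the methyl vinylogous ester and the stereocentre, none of which ionises in anhydrous TFA, stay intact.

**Compound list**

1 | 1-bromododecane | CCCCCCCCCCCCBr | starting material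
2 | (R)-epichlorohydrin, (R)-2-(chloromethyl)oxirane | ClC[C@H]1CO1 | starting material
3 | dodecylmagnesium bromide | CCCCCCCCCCCC[Mg]Br | intermediate
4 | (R)-1-chloropentadecan-2-ol | CCCCCCCCCCCCC[C@H](CCl)O | intermediate
5 | di-tert-butyl squarate, 3,4-di-tert-butoxycyclobut-3-ene-1,2-dione | CC(C)(C)OC1=C(OC(C)(C)C)C(=O)C1=O | starting material
6 | lithium (S)-1-lithiopentadecan-2-olate (same spatial arrangement as 4) | CCCCCCCCCCCCC[C@H](C[Li])O[Li] | intermediate
7 | dilithium salt of 2,3-di-tert-butoxy-4-hydroxy-4-[(R)-2-hydroxypentadecyl]cyclobut-2-en-1-one (both ring-carbinol epimers) | CCCCCCCCCCCCC[C@H](CC1(O[Li])C(OC(C)(C)C)=C(OC(C)(C)C)C1=O)O[Li] | intermediate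
8 | bis(trifluoroacetate) of 2,3-di-tert-butoxy-4-hydroxy-4-[(R)-2-hydroxypentadecyl]cyclobut-2-en-1-one | CCCCCCCCCCCCC[C@H](CC1(OC(=O)C(F)(F)F)C(OC(C)(C)C)=C(OC(C)(C)C)C1=O)OC(=O)C(F)(F)F | intermediate
9 | (R)-1-(2-tert-butoxy-3,4-dioxocyclobut-1-en-1-yl)pentadecan-2-yl trifluoroacetate | CCCCCCCCCCCCC[C@H](CC1=C(OC(C)(C)C)C(=O)C1=O)OC(=O)C(F)(F)F | intermediate
10 | 3-tert-butoxy-4-[(R)-2-hydroxypentadecyl]cyclobut-3-ene-1,2-dione | CCCCCCCCCCCCC[C@H](CC1=C(OC(C)(C)C)C(=O)C1=O)O | intermediate
11 | (R)-1-(2-tert-butoxy-3,4-dioxocyclobut-1-en-1-yl)pentadecan-2-yl acetate | CCCCCCCCCCCCC[C@H](CC1=C(OC(C)(C)C)C(=O)C1=O)OC(C)=O | intermediate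
12 | chloroacetaldehyde dimethyl acetal, 2-chloro-1,1-dimethoxyethane | COC(CCl)OC | starting material
13 | sodium methoxyacetylide | COC#C[Na] | intermediate
14 | methoxyacetylene | COC#C | intermediate
15 | lithium methoxyacetylide | COC#C[Li] | intermediate
16 | (R)-1-[2-tert-butoxy-3-hydroxy-3-(methoxyethynyl)-4-oxocyclobut-1-en-1-yl]pentadecan-2-yl acetate (both ring-carbinol epimers) | CCCCCCCCCCCCC[C@H](CC1=C(OC(C)(C)C)C(O)(C#COC)C1=O)OC(C)=O | intermediate
17 | (3Z)-2-[(R)-2-acetoxypentadecyl]-3-tert-butoxy-4-hydroxy-6-methoxyhexa-1,3-dien-5-yn-1-one (alkynyl vinylketene) | CCCCCCCCCCCCC[C@H](CC(=C=O)/C(OC(C)(C)C)=C(/O)C#COC)OC(C)=O | intermediate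
18 | ring diradical: 3-[(R)-2-acetoxypentadecyl]-2-tert-butoxy-1-hydroxy-5-methoxybenzene with phenoxyl oxygen on C4 and aryl radical at C6 | CCCCCCCCCCCCC[C@H](CC1=C(OC(C)(C)C)C(O)=[C]C(OC)=C1[O])OC(C)=O | intermediate
19 | 3-[(R)-2-acetoxypentadecyl]-2-tert-butoxy-5-methoxy-1,4-benzoquinone | CCCCCCCCCCCCC[C@H](CC1=C(OC(C)(C)C)C(=O)C=C(OC)C1=O)OC(C)=O | intermediate
20 | 3-[(R)-2-acetoxypentadecyl]-2-hydroxy-5-methoxy-1,4-benzoquinone (CNP0332196.1) | CCCCCCCCCCCCC[C@H](CC1=C(O)C(=O)C=C(OC)C1=O)OC(C)=O | target

**Step count**
Total steps: 7. Longest linear sequence: 6 (steps 1, 2, 3, 5, 6, 7); step 4 is a one-step side branch.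

**Steps most likely to fail**

Step 6. The ketene may close onto the inner alkyne carbon (five-membered closure), or the ynol ether may decompose or polymerise before ring opening. The fallback replaces the alkyne by an alkene, so that only a six-electron electrocyclisation is possible. It sets out from 14 and 11 and comes back at 19. Methoxyacetylene 14 would be hydrostannylated (Bu3SnH, AIBN) to (Z)-tributyl(2-methoxyvinyl)stannane F1. Tin–lithium exchange with n-BuLi at −78 °C should give (Z)-2-methoxyvinyllithium F2, which would add to dione 11 at the same carbonyl to give (R)-1-{2-tert-butoxy-3-hydroxy-3-[(Z)-2-methoxyvinyl]-4-oxocyclobut-1-en-1-yl}pentadecan-2-yl acetate F3. Heating F3 in toluene should open the ring to a dienylketene, which closes and enolises to the hydroquinone (R)-1-(2-tert-butoxy-3,6-dihydroxy-5-methoxyphenyl)pentadecan-2-yl acetate F4. Oxidation of F4 with Ag2O would return to quinone 19.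

Step 2. The dianion may lose lithium oxide by β-elimination on slight warming, the reductive lithiation may be incomplete, or leftover arene radical anion may transfer an electron to the squarate. The fallback makes the carbanion by two-electron halogen–metal exchange instead of single-electron reduction. It sets out from 4 and comes back at 6. A Finkelstein exchange (NaI, acetone, reflux) would convert 4 into (R)-1-iodopentadecan-2-ol F5. Treatment of F5 with t-BuLi (3 equiv) in Et2O/pentane at −78 °C should deprotonate the hydroxyl and exchange iodine for lithium, giving 6 free of arene and reductant. The sequence then continues with 5 and TFAA to 10 as in step 2.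

Step 5. The acetylide may attack the ester carbonyl, or act as a base at C1' and expel acetate by β-elimination. The fallback moves the acetylation behind the alkynylation, so that the side-chain oxygen is a non-leaving lithium alkoxide during the addition. It sets out from 10 and comes back at 16, and step 3 is skipped. Hydroxy dione 10 would be treated with 15 (2.2 equiv; the first equivalent deprotonates the hydroxyl) at −78 °C to give 3-tert-butoxy-4-hydroxy-2-[(R)-2-hydroxypentadecyl]-4-(methoxyethynyl)cyclobut-2-en-1-one F6. Selective acetylation of the secondary hydroxyl of F6 (Ac2O, pyridine, 0 °C; the tertiary propargylic hydroxyl is too hindered to react) should give 16.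

Further compounds
F1 | step 6 | (Z)-tributyl(2-methoxyvinyl)stannane | CO/C=C\[Sn](CCCC)(CCCC)CCCC
F2 | step 6 | (Z)-2-methoxyvinyllithium | CO/C=C\[Li]
F3 | step 6 | (R)-1-{2-tert-butoxy-3-hydroxy-3-[(Z)-2-methoxyvinyl]-4-oxocyclobut-1-en-1-yl}pentadecan-2-yl acetate (both ring-carbinol epimers) | CCCCCCCCCCCCC[C@H](CC1=C(OC(C)(C)C)C(O)(/C=C\OC)C1=O)OC(C)=O
F4 | step 6 | (R)-1-(2-tert-butoxy-3,6-dihydroxy-5-methoxyphenyl)pentadecan-2-yl acetate | CCCCCCCCCCCCC[C@H](Cc1c(OC(C)(C)C)c(O)cc(OC)c1O)OC(C)=O
F5 | step 2 | (R)-1-iodopentadecan-2-ol | CCCCCCCCCCCCC[C@H](CI)O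
F6 | step 5 | 3-tert-butoxy-4-hydroxy-2-[(R)-2-hydroxypentadecyl]-4-(methoxyethynyl)cyclobut-2-en-1-one (both ring-carbinol epimers) | CCCCCCCCCCCCC[C@H](CC1=C(OC(C)(C)C)C(O)(C#COC)C1=O)O
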